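The data come from a simulation for substances that don't exist.

Start from a small charge: 40 µM of catalyst among 0.020 M of starting material and 0.0210 M of reagent, in a flask read so far up to 15.0 h and asked about up to 50 h.

all flasks: starting material 0.020 M; catalyst 40 µM

|  | reagent | remark | time |
|---|---|---|---|
| theta | 0.021 M | the very flask that is asked about, followed so far |  |
| flask | 0.0210 M |  | 50 h |

theta run (percent of the starting material charged): time / h: target / % = 1.33: 0; 2.50: 3.5; 4.00: 6.9; 8.00: 13.8; 15.0: 24.2

(scatter of a reading: 1 percentage point)

- the analysis behind the earlier runs scatters by 1 percentage point, standard deviation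

1. amount of target in percent of the starting material charged, at 5.0 h, 20 h and 50 h

Reagent and starting material are charged at a ratio of 1.05, so try a plain law: rate = k[starting material][reagent], with the two brackets falling nearly together. Under that law, the ratio of charge turned into target to charge not yet turned grows nearly in a straight line with time, as in a step-growth plot.

Take this ratio from two readings: 0.0363 at 2.50 h and 0.319 at 15.0 h. The line then gives a time 44.2 h and a lag of 0.898 h. Call this the half-way clock: the time after the lag in which the ratio climbs by one and the target reaches half of the charge. It is the second-order half-life, and, with a scatter of 1 percentage point behind it, it is itself a reading.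

Test it on a reading not used for the line: at 8.00 h it gives 13.8%, and the reading is 13.8%. My reckoning for this flask is therefore 8.50% at 5.0 h, 30.2% at 20 h and 52.6% at 50 h.

The forecast says 8.7%, 30.5% and 53%, above my figures at the two earlier times, and adds: “The 50 h value is therefore quite uncertain”.

The flask gives 7.70%, 29.7% and 52.7%.

    starting material + catalyst ⇌ catalyst + intermediate (K = 0.580, k = 0.230 L mol⁻¹ s⁻¹)
    reagent + catalyst + intermediate → catalyst + target (k = 170 L² mol⁻² s⁻¹)
    2 reagent → self-condensation product (k = 2.30 × 10⁻⁴ L mol⁻¹ s⁻¹)
    starting material ⇌ dormant form (K = 0.360, k = 2.50 × 10⁻⁵ s⁻¹)

Hold the clock against the side step in which reagent meets reagent: half of that step's turnover up to 50 h is done by 7.59 h, sooner than the clock's 44.2 h, while at 50.0 h the step to target uses reagent 8.8 times as fast as the side step. At 50.0 h the flask holds 12.0% of the reagent charge against 28.8% of the starting material charge, and at 500 h the clock's line reads 91.9% of target while the flask holds 64.7%, with reagent, the limiting reagent, at 0% and starting material at 18.2%.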